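The closing of starting material into single ring is slow at 55 °C, and each flask has to be judged by how much of that slowness its time covers. The earlier run, dusk, is what stands:

- dusk (time / min: single ring / %): 2.00: 3.0; 4.00: 6.7; 6.00: 9.8; 8.00: 12.3; 10.0: 15.7; 12.0: 17.0; 15.0: 21.6

(scatter of a reading: 1 percentage point)

| flask | starting material | protic impurity | temperature | remark | time |
|---|---|---|---|---|---|
| dusk | 1.2 M | 0.016 M | 55 °C | run made earlier |  |
| grey | 0.80 M | 0.0160 M |  | at 105 °C until 80 min, from then on at 55 °C | 2.5 h |
| green | 0.80 M | 0.0160 M | 55 °C |  | 2.5 h |
| amber | 0.80 M | 0.0160 M | 80 °C |  | 2.5 h |
| teal | 0.80 M | 0.0160 M | 105 °C |  | 2.5 h |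

- percentages count the starting material that a species holds: one open dimer or ring dimer counts as two
- percentages count the starting material that a species holds: one open trimer counts as three
- single ring is meant together with its crystals
- solid, in amounts per volume of the solution: crystals
- the numbers in the tables scatter with a standard deviation of 1 percentage point
- reactions considered so far: starting material <-> single ring; 2 starting material -> open dimer; starting material + open dimer -> open trimer; open dimer -> ring dimer; crystals <-> single ring; starting material + protic impurity -> quenched substrate
- the earlier runs do not show what temperature does; that part of a forecast is a guess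

* the best flask by amount of single ring, in percent of the starting material charged; "all alike" if 1.5 percentage points covers them all (grey / green / amber / teal / all alike)
* amount of single ring at the end, in percent of the starting material charged, grey
* amount of single ring at the end, in percent of the starting material charged, green
* amount of single ring at the end, in percent of the starting material charged, amber
* amount of single ring at the end, in percent of the starting material charged, teal

The last dusk reading, 21.6% at 15.0 min, read as first-order closing and carrying the scatter of the readings, gives a rate constant of 0.0162 min⁻¹ and a closing half-life of 42.7 min. Taken as first order, this carries over to the lower charge of 0.80 M. Green, at the same temperature, therefore gets 3.51 half-lives allowed, the count being the time allowed divided by the closing half-life.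

The ladder follows from that. The dusk readings stop earlier than one half-life, so they show the start of the climb and nothing of its end. Green's time is longer than the half-life, and this reckoning leaves 8.77% of its starting material unclosed, which puts its single ring near 91.2% before any other loss. The protic impurity, the limiting reagent of the quenching step, is smaller than the starting material and can claim at most 2.00% of the charge. The open dimer routes and the effect of heat stand on no rung yet. Green is unfinished by this count, so a warmer flask may pass it, whereas the forecast names green as best. The forecast also says: “The temperature effects are guesses, so the ranges are wide.”

The flasks give amber as best: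

| Flask | Forecast | Flask gives |
|---|---|---|
| grey | 76% | 70.6% |
| green | 82% | 69.4% |
| amber | 80% | 75.1% |
| teal | 68% | 59.9% |

    starting material ⇌ single ring (K = 9.60, k = 0.200 min⁻¹, Ea = 95.0 kJ mol⁻¹, ΔH = −5.00 kJ mol⁻¹)
    2 starting material → open dimer (k = 0.0290 M⁻¹ min⁻¹, Ea = 80.0 kJ mol⁻¹)
    starting material + open dimer → open trimer (k = 1.70 M⁻¹ min⁻¹, Ea = 81.0 kJ mol⁻¹)
    open dimer → ring dimer (k = 0.0410 min⁻¹, Ea = 114 kJ mol⁻¹)
    crystals ⇌ single ring, rate k5*(cs5 - [single ring]) while solid is left; crystals form when [single ring] > cs5 (solubility = 0.440 M, k = 5.30 min⁻¹)
    starting material + protic impurity → quenched substrate (k = 1.10 M⁻¹ min⁻¹, Ea = 77.0 kJ mol⁻¹)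
    (constants at 80 °C)

Green's starting material ends at 9.10%, close to the 8.77% reckoned from its 3.51 half-lives allowed, yet its single ring stands at 69.4%. The pairing of starting material into open dimer is the main reason for that shortfall: green without this step gives 85.9%. Counted by conversion rather than by closing, amber converts half of its starting material in 2.82 min, against 0.500 h for green, so amber's time allows 53.2 such spans, more than green's 5.00, and amber's starting material stands level, at 5.63% after 1.25 h and 5.63% after 2.50 h.

The numbers in the tables were generated by integration with made-up constants; noise was put on by code.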